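**Retrosynthetic overview**
- The C11 hydroperoxide and C6=C7 are installed last by a singlet-oxygen ene reaction on a C7=C11 isopropylidene enone. The 1β-hydroxyl comes from α-face hydride reduction of a C1 ketone, itself made by γ-C–H oxidation of the C9=C10 enone.
- The strategy turns on C5, the fully substituted ring-fusion carbon of ring B that bears methyl C14 and lies two bonds (C6, C7) from the C8 ketone. Cutting C5–C6 exposes a tertiary C5 radical, generated by hydrogen-atom transfer to a C5=C14 methylene, which closes ring B 6-endo onto C6 of a vinyl ketone hung from C10 through C9–C8.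
- The cyclisation precursor comes from a ring A Weinreb amide and a 2-lithioalkene (C6, C7, C11–C13) made from 2-methylbut-3-yn-2-ol.
- Ring A is bought as 2-methylcyclohex-2-en-1-one; CBS reduction sets C3, anti hydroboration sets C4, and enolate alkylation sets C10. Ring B is the only ring formed (step 10).

Key step: step 10

Convention: eremophilane numbering is used throughout (decalin C1–C10, C15 on C4, C14 on C5, C11–C13 on C7); β is the face that carries the C4 and C5 methyls.
Remark: C7 of compounds 18–26 should form as a mixture of epimers; one epimer is drawn, and both converge when C7 becomes sp2 in step 16.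
Remark: C3 is carried as a triethylsilyl ether and C11 as a tert-butyldimethylsilyl ether so that C3 can be unmasked and esterified while C11 stays protected.

**Step 1**
Reactants: 1 2-methylcyclohex-2-en-1-one
Product: 2 (S)-2-methylcyclohex-2-en-1-ol
Conditions: (R)-2-methyl-CBS-oxazaborolidine (10 mol%), BH3·SMe2, THF, −20 °C; MeOH quench
Reagents that add atoms: none
Why: Corey–Bakshi–Shibata reduction, in which the alkenyl side of the ketone acts as the large group, so the (R)-catalyst should deliver hydride to give the (S)-carbinol that becomes C3.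

**Step 2**
Reactants: 2 (S)-2-methylcyclohex-2-en-1-ol
Product: 3 (S)-triethyl[(2-methylcyclohex-2-en-1-yl)oxy]silane
Conditions: Et3SiCl, imidazole, CH2Cl2, 0 °C
Reagents that add atoms: chlorotriethylsilane, CC[Si](Cl)(CC)CC
Why: Standard silylation of a secondary alcohol; the triethylsilyl group is chosen because it must later be cleaved in the presence of a tertiary tert-butyldimethylsilyl ether.

**Step 3**
Reactants: 3 (S)-triethyl[(2-methylcyclohex-2-en-1-yl)oxy]silane
Product: 5 (1S,2R,3S)-2-methyl-3-(triethylsilyloxy)cyclohexan-1-ol, via alkylborane 4 (not isolated)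
Conditions: BH3·THF, THF, 0 → 23 °C; then NaOH, H2O2, 0 °C
Reagents that add atoms: hydrogen peroxide, OO
Why: Hydroboration–oxidation puts boron on the less substituted alkene carbon (C5) and adds B–H syn from the face opposite the pseudoaxial allylic silyloxy group, which should set the C4 methyl cis to the C3 oxygen; the C5 carbinol configuration is lost in step 4.

**Step 4**
Reactants: 5 (1S,2R,3S)-2-methyl-3-(triethylsilyloxy)cyclohexan-1-ol
Product: 6 (2S,3S)-2-methyl-3-(triethylsilyloxy)cyclohexan-1-one
Conditions: Dess–Martin periodinane, NaHCO3, CH2Cl2, 0 → 23 °C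
Reagents that add atoms: none
Why: Buffered Dess–Martin oxidation should give the ketone without epimerising the cis C4 methyl or eliminating the β-silyloxy group.

**Step 5**
Reactants: 6 (2S,3S)-2-methyl-3-(triethylsilyloxy)cyclohexan-1-one; 7 2-bromo-N-methoxy-N-methylacetamide
Product: 9 2-[(1R,3S,4S)-3-methyl-2-oxo-4-(triethylsilyloxy)cyclohexyl]-N-methoxy-N-methylacetamide, via lithium enolate 8 (not isolated)
Conditions: LiN(i-Pr)2, THF, −78 °C; then 7, DMPU, −78 → −40 °C
Reagents that add atoms: none
Why: Kinetic enolisation takes the unhindered C10 methylene (this enolate has no β leaving group), and the enolate alkylation should occur on the face opposite the pseudoaxial C4 methyl, placing the acetamide chain trans to that methyl; a minor C10 epimer would be removed by chromatography.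

**Step 6**
Reactants: 9 2-[(1R,3S,4S)-3-methyl-2-oxo-4-(triethylsilyloxy)cyclohexyl]-N-methoxy-N-methylacetamide
Product: 10 2-[(1R,3R,4S)-3-methyl-2-methylidene-4-(triethylsilyloxy)cyclohexyl]-N-methoxy-N-methylacetamide
Conditions: Zn, CH2Br2, TiCl4, THF (preformed reagent); then 9, CH2Cl2, 0 → 23 °C
Reagents that add atoms: dibromomethane, BrCBr
Why: Takai–Lombardo methylenation is non-basic, so the two α-stereocentres and the β-silyloxy group of the hindered ketone should survive and the amide should stay untouched.

**Step 7**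
Reactants: 11 2-methylbut-3-yn-2-ol
Product: 12 3-bromo-2-methylbut-3-en-2-ol
Conditions: Et4N+ HBr2− (tetraethylammonium hydrogen dibromide), CH2Cl2, 40 °C
Reagents that add atoms: tetraethylammonium hydrogen dibromide, CC[N+](CC)(CC)CC.Br.[Br-]
Why: Markovnikov hydrobromination of the terminal alkyne by the weakly acidic, nucleophilic hydrogen dibromide salt should give the 2-bromoalkene without ionising the tertiary propargylic alcohol.

**Step 8**
Reactants: 12 3-bromo-2-methylbut-3-en-2-ol
Product: 13 [(3-bromo-2-methylbut-3-en-2-yl)oxy](tert-butyl)dimethylsilane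
Conditions: t-BuMe2SiOTf, 2,6-lutidine, CH2Cl2, 0 °C
Reagents that add atoms: tert-butyldimethylsilyl trifluoromethanesulfonate, CC(C)(C)[Si](C)(C)OS(=O)(=O)C(F)(F)F
Why: Silyl triflate silylation is the standard way to protect a tertiary alcohol.

**Step 9**
Reactants: 13 [(3-bromo-2-methylbut-3-en-2-yl)oxy](tert-butyl)dimethylsilane; 10 2-[(1R,3R,4S)-3-methyl-2-methylidene-4-(triethylsilyloxy)cyclohexyl]-N-methoxy-N-methylacetamide
Product: 15 4-(tert-butyldimethylsilyloxy)-4-methyl-3-methylidene-1-[(1R,3R,4S)-3-methyl-2-methylidene-4-(triethylsilyloxy)cyclohexyl]pentan-2-one, via vinyllithium 14 (not isolated)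
Conditions: 13, t-BuLi (2 equiv), Et2O, −78 °C; then 10, THF, −78 °C; AcOH quench at −78 °C
Reagents that add atoms: none
Why: Bromine–lithium exchange at −78 °C gives the 2-lithioalkene, which is acylated by the Weinreb amide (Weinreb ketone synthesis); the cold acidic quench releases the vinyl ketone while protonating the liberated amine so that it cannot add to the enone.

**Step 10**
Reactants: 15 4-(tert-butyldimethylsilyloxy)-4-methyl-3-methylidene-1-[(1R,3R,4S)-3-methyl-2-methylidene-4-(triethylsilyloxy)cyclohexyl]pentan-2-one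
Product: 18 11-(tert-butyldimethylsilyloxy)-3β-(triethylsilyloxy)-10βH-eremophilan-8-one (cis-fused; 4β,5β-dimethyl; 7β epimer drawn), via tertiary C5 radical 16 (not isolated), via cyclised C7 radical 17 (not isolated)
Conditions: Fe(acac)3 (0.5 equiv), PhSiH3 (2.5 equiv), EtOH/ethylene glycol 5:1, 0.02 M, 60 °C
Reagents that add atoms: none
Why: Fe(acac)3 (trivalent iron) and PhSiH3 should generate an iron hydride that hands a hydrogen atom to C14 of the exocyclic methylene, the more electron-rich of the two alkenes, and the tertiary radical 16 so formed adds to the enone terminus C6 to give α-keto radical 17, which divalent iron reduces to the enolate before ethanol protonates it. The closest known reaction is the metal-hydride hydrogen-atom-transfer reductive olefin–enone coupling (a radical conjugate addition), run here intramolecularly. Ring B closes in the 6-endo-trig mode, because the 5-exo path would attack the fully substituted, polarity-mismatched C7 and leave a primary radical. At C5, ring A should react through the chair with the C3 silyl ether and the C10 chain equatorial and the C4 methyl axial; the chain, which is trans to that methyl, reaches the axial lobe of the C5 radical on the face anti to the methyl (the flipped chair delivers C6 to the same face), so the C14 methyl ends cis to the C4 methyl and the decalin is cis-fused. C7 is set by enolate protonation, is not controlled, and is erased in step 16. The step needs hydrogen-atom transfer to the methylene rather than the enone, secured by the electronic difference between the two alkenes, and ring closure faster than a second hydrogen-atom transfer, favoured by high dilution.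

**Step 11**
Reactants: 18 11-(tert-butyldimethylsilyloxy)-3β-(triethylsilyloxy)-10βH-eremophilan-8-one
Product: 20 11-(tert-butyldimethylsilyloxy)-3β-(triethylsilyloxy)eremophil-9-en-8-one, via trimethylsilyl enol ether 19 (not isolated)
Conditions: LiN(i-Pr)2, Me3SiCl, THF, −78 °C; solvent exchange; Pd(OAc)2 (1.1 equiv), MeCN, 23 °C
Reagents that add atoms: none
Why: Ito–Saegusa oxidation: the amide base should deprotonate the open C9 methylene rather than the congested C7 methine, and the palladium enolate loses H10 by syn β-hydride elimination, which forms C9=C10 and erases the C10 stereocentre.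

**Step 12**
Reactants: 20 11-(tert-butyldimethylsilyloxy)-3β-(triethylsilyloxy)eremophil-9-en-8-one
Product: 21 11-(tert-butyldimethylsilyloxy)-3β-hydroxyeremophil-9-en-8-one
Conditions: PPTS (0.2 equiv), MeOH/CH2Cl2, 0 → 23 °C
Reagents that add atoms: none
Why: Mild acid methanolysis should cleave the secondary triethylsilyl ether selectively and leave the tertiary tert-butyldimethylsilyl ether in place.

**Step 13**
Reactants: 21 11-(tert-butyldimethylsilyloxy)-3β-hydroxyeremophil-9-en-8-one; 22 angelic acid
Product: 24 3β-angeloyloxy-11-(tert-butyldimethylsilyloxy)eremophil-9-en-8-one, via mixed anhydride 23 (not isolated)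
Conditions: 22, 2,4,6-trichlorobenzoyl chloride, Et3N, toluene, 23 °C; then 21, 80 °C
Reagents that add atoms: none
Why: Yamaguchi esterification through the mixed anhydride should acylate the hindered axial C3 alcohol; it is run without a nucleophilic pyridine catalyst to suppress isomerisation of the angelate to the tiglate.

**Step 14**
Reactants: 24 3β-angeloyloxy-11-(tert-butyldimethylsilyloxy)eremophil-9-en-8-one
Product: 25 3β-angeloyloxy-11-(tert-butyldimethylsilyloxy)eremophil-9-ene-1,8-dione
Conditions: Rh2(cap)4 (cap = caprolactamate, 1 mol%), t-BuOOH (70% in water, 5 equiv), ClCH2CH2Cl, 40 °C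
Reagents that add atoms: tert-butyl hydroperoxide, CC(C)(C)OO
Why: Dirhodium-catalysed allylic oxidation by tert-butylperoxyl radicals converts an enone into an ene-1,4-dione at its γ-methylene; C1 is the only such position because C7 is still sp3, and the neutral medium should spare the β-acyloxy ketone that is formed.

**Step 15**
Reactants: 25 3β-angeloyloxy-11-(tert-butyldimethylsilyloxy)eremophil-9-ene-1,8-dione
Product: 26 3β-angeloyloxy-11-hydroxyeremophil-9-ene-1,8-dione
Conditions: 48% aq. HF, MeCN, 0 → 23 °C
Reagents that add atoms: none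
Why: Acidic fluoride desilylation cleaves the tertiary silyl ether under conditions that should tolerate the ester and the base-sensitive β-acyloxy ketone.

**Step 16**
Reactants: 26 3β-angeloyloxy-11-hydroxyeremophil-9-ene-1,8-dione
Product: 27 3β-angeloyloxyeremophila-7(11),9-diene-1,8-dione
Conditions: Burgess reagent (methyl N-(triethylammoniosulfonyl)carbamate), toluene, 50 °C
Reagents that add atoms: none
Why: Burgess dehydration of the tertiary β-ketol by syn elimination towards the acidic C7–H should give the conjugated C7=C11 isopropylidene under neutral conditions and removes the C7 stereocentre; any isopropenyl isomer should move into conjugation on silica.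

**Step 17**
Reactants: 27 3β-angeloyloxyeremophila-7(11),9-diene-1,8-dione
Product: 28 3β-angeloyloxy-1β-hydroxyeremophila-7(11),9-dien-8-one
Conditions: NaBH4 (1 equiv), CeCl3·7H2O, MeOH, −78 °C; AcOH quench
Reagents that add atoms: none
Why: Luche 1,2-reduction should take the C1 carbonyl in preference to C8, which is cross-conjugated and flanked by the isopropylidene; hydride should arrive from the α-face because the β-face of C1 is screened by the axial C14 methyl and the axial C3 ester, which sets the 1β-hydroxyl.

**Step 18**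
Reactants: 28 3β-angeloyloxy-1β-hydroxyeremophila-7(11),9-dien-8-one
Product: 29 (1R,3S,4R,5R)-3-angeloyloxy-11-hydroperoxy-1-hydroxyeremophila-6,9-dien-8-one (CNP0300636.1)
Conditions: O2, tetraphenylporphyrin (cat.), CH2Cl2, visible light, −20 °C
Reagents that add atoms: oxygen, O=O
Why: Schenck ene reaction of singlet oxygen with the tetrasubstituted C7=C11 alkene; in α,β-unsaturated ketones hydrogen is taken from the alkyl group geminal to the carbonyl (C6), so oxygen should bond to C11 and the double bond shift to C6=C7, with no new stereocentre formed.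

**Compound list**
1 | 2-methylcyclohex-2-en-1-one | CC1=CCCCC1=O | starting material
2 | (S)-2-methylcyclohex-2-en-1-ol | O[C@H]1CCCC=C1C | intermediate
3 | (S)-triethyl[(2-methylcyclohex-2-en-1-yl)oxy]silane | CC[Si](CC)(CC)O[C@H]1CCCC=C1C | intermediate
4 | alkylborane from 3 (boron on C5, trans to the C4 methyl) | B[C@@H]1[C@@H](C)[C@@H](O[Si](CC)(CC)CC)CCC1 | intermediate
5 | (1S,2R,3S)-2-methyl-3-(triethylsilyloxy)cyclohexan-1-ol | O[C@@H]1[C@@H](C)[C@@H](O[Si](CC)(CC)CC)CCC1 | intermediate
6 | (2S,3S)-2-methyl-3-(triethylsilyloxy)cyclohexan-1-one | O=C1[C@@H](C)[C@@H](O[Si](CC)(CC)CC)CCC1 | intermediate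
7 | 2-bromo-N-methoxy-N-methylacetamide | BrCC(=O)N(C)OC | starting material
8 | lithium enolate of 6 (C5–C10 enolate) | [Li]OC1=CCC[C@H](O[Si](CC)(CC)CC)[C@@H]1C | intermediate
9 | 2-[(1R,3S,4S)-3-methyl-2-oxo-4-(triethylsilyloxy)cyclohexyl]-N-methoxy-N-methylacetamide | O=C1[C@@H](C)[C@@H](O[Si](CC)(CC)CC)CC[C@@H]1CC(=O)N(C)OC | intermediate
10 | 2-[(1R,3R,4S)-3-methyl-2-methylidene-4-(triethylsilyloxy)cyclohexyl]-N-methoxy-N-methylacetamide | C=C1[C@@H](C)[C@@H](O[Si](CC)(CC)CC)CC[C@@H]1CC(=O)N(C)OC | intermediate
11 | 2-methylbut-3-yn-2-ol | CC(C)(O)C#C | starting material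
12 | 3-bromo-2-methylbut-3-en-2-ol | CC(C)(O)C(Br)=C | intermediate
13 | [(3-bromo-2-methylbut-3-en-2-yl)oxy](tert-butyl)dimethylsilane | C=C(Br)C(C)(C)O[Si](C)(C)C(C)(C)C | intermediate
14 | 3-(tert-butyldimethylsilyloxy)-3-methylbut-1-en-2-yllithium | [Li]C(=C)C(C)(C)O[Si](C)(C)C(C)(C)C | intermediate
15 | 4-(tert-butyldimethylsilyloxy)-4-methyl-3-methylidene-1-[(1R,3R,4S)-3-methyl-2-methylidene-4-(triethylsilyloxy)cyclohexyl]pentan-2-one | C=C1[C@@H](C)[C@@H](O[Si](CC)(CC)CC)CC[C@@H]1CC(=O)C(=C)C(C)(C)O[Si](C)(C)C(C)(C)C | intermediate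
16 | tertiary C5 radical from 15 | C[C]1[C@@H](C)[C@@H](O[Si](CC)(CC)CC)CC[C@@H]1CC(=O)C(=C)C(C)(C)O[Si](C)(C)C(C)(C)C | intermediate
17 | cyclised α-keto C7 radical | CC[Si](CC)(CC)O[C@H]1CC[C@@H]2CC(=O)[C](C(C)(C)O[Si](C)(C)C(C)(C)C)C[C@]2(C)[C@H]1C | intermediate
18 | 11-(tert-butyldimethylsilyloxy)-3β-(triethylsilyloxy)-10βH-eremophilan-8-one (cis-fused, 7β epimer drawn) | CC[Si](CC)(CC)O[C@H]1CC[C@@H]2CC(=O)[C@@H](C(C)(C)O[Si](C)(C)C(C)(C)C)C[C@]2(C)[C@H]1C | intermediate
19 | C8–C9 trimethylsilyl enol ether of 18 | CC[Si](CC)(CC)O[C@H]1CC[C@@H]2C=C(O[Si](C)(C)C)[C@@H](C(C)(C)O[Si](C)(C)C(C)(C)C)C[C@]2(C)[C@H]1C | intermediate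
20 | 11-(tert-butyldimethylsilyloxy)-3β-(triethylsilyloxy)eremophil-9-en-8-one | CC[Si](CC)(CC)O[C@H]1CCC2=CC(=O)[C@@H](C(C)(C)O[Si](C)(C)C(C)(C)C)C[C@]2(C)[C@H]1C | intermediate
21 | 11-(tert-butyldimethylsilyloxy)-3β-hydroxyeremophil-9-en-8-one | O[C@H]1CCC2=CC(=O)[C@@H](C(C)(C)O[Si](C)(C)C(C)(C)C)C[C@]2(C)[C@H]1C | intermediate
22 | angelic acid, (Z)-2-methylbut-2-enoic acid | C/C=C(/C)C(=O)O | starting material
23 | angelic 2,4,6-trichlorobenzoic anhydride | C/C=C(/C)C(=O)OC(=O)c1c(Cl)cc(Cl)cc1Cl | intermediate
24 | 3β-angeloyloxy-11-(tert-butyldimethylsilyloxy)eremophil-9-en-8-one | C/C=C(/C)C(=O)O[C@H]1CCC2=CC(=O)[C@@H](C(C)(C)O[Si](C)(C)C(C)(C)C)C[C@]2(C)[C@H]1C | intermediate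
25 | 3β-angeloyloxy-11-(tert-butyldimethylsilyloxy)eremophil-9-ene-1,8-dione | C/C=C(/C)C(=O)O[C@H]1CC(=O)C2=CC(=O)[C@@H](C(C)(C)O[Si](C)(C)C(C)(C)C)C[C@]2(C)[C@H]1C | intermediate
26 | 3β-angeloyloxy-11-hydroxyeremophil-9-ene-1,8-dione | C/C=C(/C)C(=O)O[C@H]1CC(=O)C2=CC(=O)[C@@H](C(C)(C)O)C[C@]2(C)[C@H]1C | intermediate
27 | 3β-angeloyloxyeremophila-7(11),9-diene-1,8-dione | C/C=C(/C)C(=O)O[C@H]1CC(=O)C2=CC(=O)C(=C(C)C)C[C@]2(C)[C@H]1C | intermediate
28 | 3β-angeloyloxy-1β-hydroxyeremophila-7(11),9-dien-8-one | C/C=C(/C)C(=O)O[C@H]1C[C@@H](O)C2=CC(=O)C(=C(C)C)C[C@]2(C)[C@H]1C | intermediate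
29 | (1R,3S,4R,5R)-3-angeloyloxy-11-hydroperoxy-1-hydroxyeremophila-6,9-dien-8-one | C/C=C(/C)C(=O)O[C@H]1C[C@@H](O)C2=CC(=O)C(C(C)(C)OO)=C[C@]2(C)[C@H]1C | target

**Step count**
Total: 18 steps. Longest linear sequence: 16 steps (steps 1–6 and 9–18, from 2-methylcyclohex-2-en-1-one); steps 7 and 8 make the side-chain fragment.

**Three steps most likely to fail**

Step 10. The iron hydride may quench the tertiary radical, or reduce the enone, before the ring closes, so that simple hydrogenation of the methylene or of the vinyl ketone competes with cyclisation. The fallback generates the same C5 radical without a metal hydride and with the hydrogen donor kept scarce. It sets out from 10: cobalt-mediated Markovnikov hydrobromination (Co(acac)2, TsBr, t-BuOOH, Et3SiH, n-PrOH, 23 °C) should give the tertiary C5 bromide F1. Acylation of vinyllithium 14 with F1, as in step 9, should give the bromo enone F2. Slow addition of Bu3SnH with AIBN in benzene at 80 °C should then close ring B through radicals 16 and 17, returning to the route at 18.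

Step 14. Hydrogen abstraction at C1 may be slow because the stereoelectronically aligned axial C1–H lies between the C14 methyl and the C3 ester, so oxidation at other C–H bonds or incomplete conversion may result. The fallback replaces radical C–H oxidation by a two-electron oxidation of a dienol ether. It sets out from 24: Me3SiOTf and Et3N in CH2Cl2 should give the extended trimethylsilyl dienol ether F3. Buffered mCPBA at −20 °C (vinylogous Rubottom oxidation) should give the 1-hydroxy enone F4, as either C1 epimer. Dess–Martin oxidation then returns to the route at 25.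

Step 17. Hydride may not discriminate cleanly between the two carbonyl groups of the ene-dione, so that C8 is reduced as well. The fallback gives up the chemoselective reduction. It sets out from 27: excess NaBH4 and CeCl3·7H2O in MeOH at −40 °C should reduce both carbonyls, C1 again from the α-face, to the 1β,8-diol F5. MnO2 in CH2Cl2 should then reoxidise only the doubly allylic C8 carbinol, leaving the screened axial C1 alcohol, and return to the route at 28.

**Further compounds**
F1 | step 10 | 2-[(1R,3S,4S)-2-bromo-2,3-dimethyl-4-(triethylsilyloxy)cyclohexyl]-N-methoxy-N-methylacetamide (C5 epimers) | CC1(Br)[C@@H](C)[C@@H](O[Si](CC)(CC)CC)CC[C@@H]1CC(=O)N(C)OC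
F2 | step 10 | 1-[(1R,3S,4S)-2-bromo-2,3-dimethyl-4-(triethylsilyloxy)cyclohexyl]-4-(tert-butyldimethylsilyloxy)-4-methyl-3-methylidenepentan-2-one (C5 epimers) | CC1(Br)[C@@H](C)[C@@H](O[Si](CC)(CC)CC)CC[C@@H]1CC(=O)C(=C)C(C)(C)O[Si](C)(C)C(C)(C)C
F3 | step 14 | 3β-angeloyloxy-11-(tert-butyldimethylsilyloxy)-8-(trimethylsilyloxy)eremophila-1(10),8-diene | C/C=C(/C)C(=O)O[C@H]1CC=C2C=C(O[Si](C)(C)C)[C@@H](C(C)(C)O[Si](C)(C)C(C)(C)C)C[C@]2(C)[C@H]1C
F4 | step 14 | 3β-angeloyloxy-11-(tert-butyldimethylsilyloxy)-1-hydroxyeremophil-9-en-8-one (C1 epimers) | C/C=C(/C)C(=O)O[C@H]1CC(O)C2=CC(=O)[C@@H](C(C)(C)O[Si](C)(C)C(C)(C)C)C[C@]2(C)[C@H]1C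
F5 | step 17 | 3β-angeloyloxyeremophila-7(11),9-diene-1β,8-diol (C8 epimers) | C/C=C(/C)C(=O)O[C@H]1C[C@@H](O)C2=CC(O)C(=C(C)C)C[C@]2(C)[C@H]1C
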